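**Retrosynthetic overview**

1. Teferin ⇒ jaeschkeanadiol + vanillic acid (acylation of the C4 oxygen, last). Atom numbers are the azulene numbers of the target: C3 carbinol, C3a/C8a ring fusion, C4 ester carbon, C6=C7 alkene.
2. Cycloheptene ring ⇒ formal (5+2) annulation: a tertiary C8a radical adds to vinyltriphenylphosphonium (C8–C8a), and the ylide so formed closes onto a C6 methyl ketone by Wittig reaction (C6=C7). The cyclopentane is present first; the seven-membered ring is formed second.
3. Enabling feature: the quaternary C8a lies β to the C3 oxygen, and O–C4–C5–C6(CH3)= is an aldol pattern. C8a–C3a–C4–C5–C6 is therefore a five-carbon chain that can end in a radical precursor and a ketone, while C7 and C8 carry only hydrogen and can come from a vinyl group.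
4. That chain on the ring ⇒ copper-catalysed enantioselective conjugate borylation of 3-methylcyclopent-2-en-1-one with aldol trapping by a C4–C6 aldehyde; the ring ketone (C3) then takes the isopropyl group.
5. Stereochemistry: only the boron-bearing carbon is set by the catalyst. It relays to C3a, C4 and C3, is erased as a radical in the key step, and is rewritten at C8a under control of C3a.

Key step: step 7

Assumption: the copper/QuinoxP* borylation is taken to give the (3R)-boronate with the (R,R)-ligand; if the sense is opposite, the (S,S)-ligand is used and nothing else changes.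

**Route**

Step 1
Reactants: 1 ethyl 2-(2-methyl-1,3-dioxolan-2-yl)acetate
Product: 2 2-(2-methyl-1,3-dioxolan-2-yl)acetaldehyde
Conditions: iBu2AlH (1.05 equiv), CH2Cl2, −78 °C; then aq. potassium sodium tartrate
Reagents that add atoms: none
Why: Partial reduction of an ester to the aldehyde (DIBAL-H reduction), which stops at the aluminium hemiacetal at −78 °C; the ketal is inert and no stereocenter is involved.

Step 2
Reactants: 3 3-methylcyclopent-2-en-1-one; 2 2-(2-methyl-1,3-dioxolan-2-yl)acetaldehyde
Product: 5 (2S,3R)-2-[(1S)-1-hydroxy-2-(2-methyl-1,3-dioxolan-2-yl)ethyl]-3-methyl-3-(4,4,5,5-tetramethyl-1,3,2-dioxaborolan-2-yl)cyclopentan-1-one, via boron enolate 4 (not isolated)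
Conditions: B2pin2 (1.1 equiv), [Cu(MeCN)4]PF6 (5 mol%), (R,R)-QuinoxP* (6 mol%), LiOtBu (10 mol%), DMSO/THF, rt; then 2 (1.3 equiv), 0 °C; aq. NH4Cl
Reagents that add atoms: bis(pinacolato)diboron, CC1(C)OB(OC1(C)C)B1OC(C)(C)C(C)(C)O1
Why: Copper-catalysed enantioselective conjugate borylation of a β-substituted cyclic enone should set the boron-bearing tertiary carbon (3R) and give boron enolate 4 regiospecifically, and the aldol addition of 4 to 2 through a closed six-membered chair transition state (E enolate, hence anti) on the ring face opposite to the pinacolboryl group should set C2 and the carbinol carbon (both S).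

Step 3
Reactants: 5 the aldol adduct
Product: 6 (2S,3R)-2-[(1S)-1-(tert-butyldimethylsilyloxy)-2-(2-methyl-1,3-dioxolan-2-yl)ethyl]-3-methyl-3-(4,4,5,5-tetramethyl-1,3,2-dioxaborolan-2-yl)cyclopentan-1-one
Conditions: TBSOTf (1.2 equiv), 2,6-lutidine (2 equiv), CH2Cl2, −78 °C
Reagents that add atoms: tert-butyldimethylsilyl trifluoromethanesulfonate, CC(C)(C)[Si](C)(C)OS(=O)(=O)C(F)(F)F
Why: Silyl ether protection of the secondary alcohol with a silyl triflate and a hindered base, fast enough at −78 °C that ketone, ketone-derived ketal and boronate should stay untouched; no stereocenter changes.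

Step 4
Reactants: 6 the silyl-protected ketone
Product: 7 (1R,2S,3R)-2-[(1S)-1-(tert-butyldimethylsilyloxy)-2-(2-methyl-1,3-dioxolan-2-yl)ethyl]-3-methyl-1-(propan-2-yl)-3-(4,4,5,5-tetramethyl-1,3,2-dioxaborolan-2-yl)cyclopentan-1-ol
Conditions: iPrMgCl (3 equiv), CeCl3 (3 equiv, dried), THF, −78 °C; aq. NH4Cl
Reagents that add atoms: isopropylmagnesium chloride, CC(C)[Mg]Cl
Why: 1,2-Addition of an organocerium reagent (low basicity, little β-hydride reduction) to the cyclopentanone from the face opposite to the C2 side chain should give the tertiary carbinol with hydroxyl cis and isopropyl trans to that chain (1R); the hindered tertiary boronate is not expected to be attacked at −78 °C.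

Step 5
Reactants: 7 the tertiary alcohol
Product: 8 (4S)-4-(tert-butyldimethylsilyloxy)-4-[(1S,2R,5R)-2-hydroxy-5-methyl-2-(propan-2-yl)-5-(4,4,5,5-tetramethyl-1,3,2-dioxaborolan-2-yl)cyclopentyl]butan-2-one
Conditions: PPTS (0.2 equiv), acetone/H2O (10:1), 50 °C
Reagents that add atoms: water, O
Why: Mild acid-catalysed ketal hydrolysis (transketalisation to acetone) should free the methyl ketone while the secondary silyl ether, the tertiary alcohol and the pinacol boronate survive; no stereocenter is touched.

Step 6
Reactants: 8 the boronate methyl ketone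
Product: 9 potassium trifluoro{(1R,2S,3R)-2-[(1S)-1-(tert-butyldimethylsilyloxy)-3-oxobutyl]-3-hydroxy-1-methyl-3-(propan-2-yl)cyclopentyl}borate
Conditions: KHF2 (4 equiv, aq.), MeOH, 0 °C to rt; extraction into acetone
Reagents that add atoms: potassium hydrogen difluoride, F.[F-].[K+]
Why: Ligand exchange at boron (pinacol boronate to trifluoroborate, no change at carbon) should give a radical precursor that is oxidised at moderate potential; alkyl silyl ethers and ketones tolerate KHF2.

Step 7
Reactants: 9 the potassium trifluoroborate; 10 vinyltriphenylphosphonium bromide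
Product: 12 (3R,3aS,4S,8aR)-4-(tert-butyldimethylsilyloxy)-6,8a-dimethyl-3-(propan-2-yl)-1,2,3,3a,4,5,8,8a-octahydroazulen-3-ol, via phosphorus ylide 11 (not isolated)
Conditions: 10 (1.3 equiv, added over 4 h), 4CzIPN (3 mol%), KF (2 equiv), dry DMSO, blue LEDs (450 nm), 25 °C
Reagents that add atoms: none
Why: Proposed new method: photoexcited 4CzIPN oxidises the tertiary trifluoroborate of 9 to the planar tertiary radical at the future C8a (BF3 is taken up by KF), this nucleophilic radical adds to the CH2 terminus of the electron-poor vinylphosphonium salt 10 (Giese-type addition, C8–C8a), the α-phosphonio radical is reduced by the 4CzIPN radical anion to the non-stabilised ylide 11, and 11 olefinates the C6 methyl ketone of the same molecule (Wittig reaction, C6=C7, Ph3P=O leaves). The closest known reaction types are the light-driven three-component olefination in which a radical adds to a vinylphosphonium salt and the reduced adduct olefinates a carbonyl compound, the photoredox Giese addition of alkyl trifluoroborates, and the Schweizer annulation (conjugate addition to a vinylphosphonium salt followed by intramolecular Wittig reaction); new is the ring-closing use with a tertiary boron radical precursor and a ketone. The seven-membered ring is closed in the Wittig event by attack of the ylide carbon C7 on the ketone carbon C6 through a bicyclic oxaphosphetane, so the step is a formal (5+2) annulation of the chain C8a–C3a–C4–C5–C6 with the two vinyl carbons. The quaternary stereocenter C8a is set in the irreversible radical addition, in which 10 should approach the cyclopentyl radical on the face opposite to the bulky C3a side chain, so that C8 ends trans to C4 (trans ring fusion, 8aR) whatever the configuration at boron was. The step needs the ylide to find only the C6 ketone (the former ring ketone is already the tertiary alcohol, so no five-membered ring can form), the alkene to sit at C6=C7 (fixed by the Wittig mechanism) and the β-silyloxy ketone to survive (the ylide is made by electron transfer, so no external base is present).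

Step 8
Reactants: 12 the silyl-protected bicycle
Product: 13 jaeschkeanadiol, (3R,3aS,4S,8aR)-6,8a-dimethyl-3-(propan-2-yl)-1,2,3,3a,4,5,8,8a-octahydroazulene-3,4-diol
Conditions: TBAF (3 equiv), THF, 40 °C
Reagents that add atoms: none
Why: Fluoride-mediated cleavage of the silyl ether (desilylation); tertiary alcohol and trisubstituted alkene are inert and no stereocenter is touched.

Step 9
Reactants: 13 jaeschkeanadiol; 14 4-acetoxy-3-methoxybenzoic acid
Product: 15 (3R,3aS,4S,8aR)-3-hydroxy-6,8a-dimethyl-3-(propan-2-yl)-1,2,3,3a,4,5,8,8a-octahydroazulen-4-yl 4-acetoxy-3-methoxybenzoate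
Conditions: 14 (1.5 equiv), DCC (1.6 equiv), DMAP (0.3 equiv), CH2Cl2, rt
Reagents that add atoms: none
Why: Steglich esterification (carbodiimide activation, DMAP acyl transfer) should acylate only the secondary C4 hydroxyl because the C3 hydroxyl is tertiary and hindered; the acyl–oxygen bond is formed, so C4 keeps its configuration.

Step 10
Reactants: 15 O-acetylteferin
Product: 16 teferin, (3R,3aS,4S,8aR)-3-hydroxy-6,8a-dimethyl-3-(propan-2-yl)-1,2,3,3a,4,5,8,8a-octahydroazulen-4-yl 4-hydroxy-3-methoxybenzoate
Conditions: pyrrolidine (5 equiv), CH2Cl2, 0 °C to rt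
Reagents that add atoms: none
Why: Chemoselective aminolysis of the aryl acetate, which is far more electrophilic than the hindered secondary aroate, should free the phenol and give the target.

**Compound list**

1 | ethyl 2-(2-methyl-1,3-dioxolan-2-yl)acetate | CCOC(=O)CC1(C)OCCO1 | starting material
2 | 2-(2-methyl-1,3-dioxolan-2-yl)acetaldehyde | O=CCC1(C)OCCO1 | intermediate
3 | 3-methylcyclopent-2-en-1-one | CC1=CC(=O)CC1 | starting material
4 | boron enolate, 2-{[(3R)-3-methyl-3-(4,4,5,5-tetramethyl-1,3,2-dioxaborolan-2-yl)cyclopent-1-en-1-yl]oxy}-4,4,5,5-tetramethyl-1,3,2-dioxaborolane | C[C@]1(B2OC(C)(C)C(C)(C)O2)CCC(OB2OC(C)(C)C(C)(C)O2)=C1 | intermediate (not isolated)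
5 | (2S,3R)-2-[(1S)-1-hydroxy-2-(2-methyl-1,3-dioxolan-2-yl)ethyl]-3-methyl-3-(4,4,5,5-tetramethyl-1,3,2-dioxaborolan-2-yl)cyclopentan-1-one | CC1(OCCO1)C[C@H](O)[C@H]2C(=O)CC[C@]2(C)B3OC(C)(C)C(C)(C)O3 | intermediate
6 | (2S,3R)-2-[(1S)-1-(tert-butyldimethylsilyloxy)-2-(2-methyl-1,3-dioxolan-2-yl)ethyl]-3-methyl-3-(4,4,5,5-tetramethyl-1,3,2-dioxaborolan-2-yl)cyclopentan-1-one | CC1(OCCO1)C[C@H](O[Si](C)(C)C(C)(C)C)[C@H]2C(=O)CC[C@]2(C)B3OC(C)(C)C(C)(C)O3 | intermediate
7 | (1R,2S,3R)-2-[(1S)-1-(tert-butyldimethylsilyloxy)-2-(2-methyl-1,3-dioxolan-2-yl)ethyl]-3-methyl-1-(propan-2-yl)-3-(4,4,5,5-tetramethyl-1,3,2-dioxaborolan-2-yl)cyclopentan-1-ol | CC1(OCCO1)C[C@H](O[Si](C)(C)C(C)(C)C)[C@H]2[C@](O)(C(C)C)CC[C@]2(C)B3OC(C)(C)C(C)(C)O3 | intermediate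
8 | (4S)-4-(tert-butyldimethylsilyloxy)-4-[(1S,2R,5R)-2-hydroxy-5-methyl-2-(propan-2-yl)-5-(4,4,5,5-tetramethyl-1,3,2-dioxaborolan-2-yl)cyclopentyl]butan-2-one | CC(=O)C[C@H](O[Si](C)(C)C(C)(C)C)[C@H]1[C@](O)(C(C)C)CC[C@]1(C)B2OC(C)(C)C(C)(C)O2 | intermediate
9 | potassium trifluoro{(1R,2S,3R)-2-[(1S)-1-(tert-butyldimethylsilyloxy)-3-oxobutyl]-3-hydroxy-1-methyl-3-(propan-2-yl)cyclopentyl}borate | CC(=O)C[C@H](O[Si](C)(C)C(C)(C)C)[C@H]1[C@](O)(C(C)C)CC[C@]1(C)[B-](F)(F)F.[K+] | intermediate
10 | vinyltriphenylphosphonium bromide | C=C[P+](c1ccccc1)(c1ccccc1)c1ccccc1.[Br-] | starting material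
11 | phosphorus ylide, (4S)-4-(tert-butyldimethylsilyloxy)-4-{(1S,2R,5R)-2-hydroxy-5-methyl-2-(propan-2-yl)-5-[2-(triphenylphosphoranylidene)ethyl]cyclopentyl}butan-2-one | CC(=O)C[C@H](O[Si](C)(C)C(C)(C)C)[C@H]1[C@](O)(C(C)C)CC[C@]1(C)CC=P(c1ccccc1)(c1ccccc1)c1ccccc1 | intermediate (not isolated)
12 | (3R,3aS,4S,8aR)-4-(tert-butyldimethylsilyloxy)-6,8a-dimethyl-3-(propan-2-yl)-1,2,3,3a,4,5,8,8a-octahydroazulen-3-ol | CC(C)(C)[Si](C)(C)O[C@H]1CC(C)=CC[C@@]2(C)CC[C@@](O)(C(C)C)[C@H]12 | intermediate
13 | jaeschkeanadiol, (3R,3aS,4S,8aR)-6,8a-dimethyl-3-(propan-2-yl)-1,2,3,3a,4,5,8,8a-octahydroazulene-3,4-diol | O[C@H]1CC(C)=CC[C@@]2(C)CC[C@@](O)(C(C)C)[C@H]12 | intermediate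
14 | 4-acetoxy-3-methoxybenzoic acid | COc1cc(C(=O)O)ccc1OC(C)=O | starting material
15 | O-acetylteferin, (3R,3aS,4S,8aR)-3-hydroxy-6,8a-dimethyl-3-(propan-2-yl)-1,2,3,3a,4,5,8,8a-octahydroazulen-4-yl 4-acetoxy-3-methoxybenzoate | COc1cc(C(=O)O[C@H]2CC(C)=CC[C@@]3(C)CC[C@@](O)(C(C)C)[C@H]23)ccc1OC(C)=O | intermediate
16 | teferin | COc1cc(C(=O)O[C@H]2CC(C)=CC[C@@]3(C)CC[C@@](O)(C(C)C)[C@H]23)ccc1O | target

**Step count and risks**

Total steps: 10. Longest linear sequence: 10 steps (1 → 2 → 5 → 6 → 7 → 8 → 9 → 12 → 13 → 15 → 16).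

Steps most likely to fail:

1. Step 7 (Proposed new method). The ylide may be intercepted before it closes the ring: by capture with boron trifluoride, by protonation with traces of water, or by conjugate addition to a second molecule of 10. Proton transfer from C5 to the ylide may start β-elimination of the silyloxy group. The radical addition may also show poor facial selectivity at C8a. The fallback uses known polar chemistry and keeps the configuration at the boron-bearing carbon, which already has boron where C8 must go. It sets out from 7: after deprotonation of the tertiary alcohol, Matteson homologation with chloromethyllithium (BrCH2Cl, nBuLi, THF, −78 °C to rt; 1,2-shift with retention) gives the homologated pinacol boronate F1. Zweifel olefination (vinylmagnesium bromide, then I2 and NaOMe) gives the allyl compound F2, ketal hydrolysis as in step 5 gives the methyl ketone F3, and Wittig methylenation (Ph3P=CH2, THF) gives the diene F4. Ring-closing metathesis with second-generation Grubbs catalyst (CH2Cl2, 40 °C) closes C6=C7, and the fallback comes back to the route at 12.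

2. Step 2. The pinacolboron enolate may be protonated or react sluggishly with the enolisable aldehyde, the aldol may revert, or the anti and facial selectivities may be low. The fallback stores the enolate position in a carbon–bromine bond and runs the aldol as a separate metal-enolate reaction. It sets out from 3: the borylation is run as in step 2 to enolate 4, which is quenched with N-bromosuccinimide at −78 °C to give the bromo ketone F5 (used at once, since vicinal bromo boronates can eliminate). A Reformatsky reaction of F5 with 2 (activated Zn, THF, 0 °C) through the zinc enolate of defined position then gives the anti aldol, and the fallback comes back to the route at 5.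

3. Step 4. The secondary organometallic may reduce the hindered ketone by β-hydride transfer or enolise it, may complex the boronate, or may add with low facial selectivity. The fallback uses an sp2 nucleophile without transferable β-hydride and sets the isopropyl group afterwards. It sets out from 6: isopropenylmagnesium bromide with CeCl3 (THF, −78 °C) gives the isopropenyl carbinol F6, and hydrogenation of its 1,1-disubstituted alkene (H2, Pd/C, EtOAc; no other alkene is present at this stage) gives 7, where the fallback comes back to the route.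

**Further compounds**

F1 | step 7 | (1R,2S,3S)-2-[(1S)-1-(tert-butyldimethylsilyloxy)-2-(2-methyl-1,3-dioxolan-2-yl)ethyl]-3-methyl-1-(propan-2-yl)-3-[(4,4,5,5-tetramethyl-1,3,2-dioxaborolan-2-yl)methyl]cyclopentan-1-ol | CC1(OCCO1)C[C@H](O[Si](C)(C)C(C)(C)C)[C@H]2[C@](O)(C(C)C)CC[C@]2(C)CB3OC(C)(C)C(C)(C)O3
F2 | step 7 | (1R,2S,3R)-2-[(1S)-1-(tert-butyldimethylsilyloxy)-2-(2-methyl-1,3-dioxolan-2-yl)ethyl]-3-methyl-1-(propan-2-yl)-3-(prop-2-en-1-yl)cyclopentan-1-ol | CC1(OCCO1)C[C@H](O[Si](C)(C)C(C)(C)C)[C@H]2[C@](O)(C(C)C)CC[C@]2(C)CC=C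
F3 | step 7 | (4S)-4-(tert-butyldimethylsilyloxy)-4-[(1S,2R,5R)-2-hydroxy-5-methyl-2-(propan-2-yl)-5-(prop-2-en-1-yl)cyclopentyl]butan-2-one | CC(=O)C[C@H](O[Si](C)(C)C(C)(C)C)[C@H]1[C@](O)(C(C)C)CC[C@]1(C)CC=C
F4 | step 7 | (1R,2S,3R)-2-[(1S)-1-(tert-butyldimethylsilyloxy)-3-methylbut-3-en-1-yl]-3-methyl-1-(propan-2-yl)-3-(prop-2-en-1-yl)cyclopentan-1-ol | CC(=C)C[C@H](O[Si](C)(C)C(C)(C)C)[C@H]1[C@](O)(C(C)C)CC[C@]1(C)CC=C
F5 | step 2 | (3R)-2-bromo-3-methyl-3-(4,4,5,5-tetramethyl-1,3,2-dioxaborolan-2-yl)cyclopentan-1-one (either configuration at C2) | C[C@]1(B2OC(C)(C)C(C)(C)O2)CCC(=O)C1Br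
F6 | step 4 | (1S,2S,3R)-2-[(1S)-1-(tert-butyldimethylsilyloxy)-2-(2-methyl-1,3-dioxolan-2-yl)ethyl]-3-methyl-1-(prop-1-en-2-yl)-3-(4,4,5,5-tetramethyl-1,3,2-dioxaborolan-2-yl)cyclopentan-1-ol | CC1(OCCO1)C[C@H](O[Si](C)(C)C(C)(C)C)[C@H]2[C@](O)(C(C)=C)CC[C@]2(C)B3OC(C)(C)C(C)(C)O3
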